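The runs are calculated with constants of no real substance; noise was put on by code.

At early times the red flask makes target fast and then bends. I want to know what remains of its free enzyme, so I reckon with the fraction left and not with the target made.

| flask | substrate | free enzyme | temperature | remark | time |
|---|---|---|---|---|---|
| red | 44 mM | 0.01 mol% | 37 °C | the very flask that is asked about, followed so far |  |
| grey | 44 mM | 0.015 mol% | 22 °C | run made earlier |  |
| flask | 44 mM | 0.01 mol% | 37 °C |  | 4.0 h |

| run | time / h | target / % |
|---|---|---|
| red | 0.200 | 3.6 |
| red | 0.667 | 5.6 |
| red | 1.00 | 7.4 |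
| red | 1.50 | 9.2 |
| red | 2.50 | 9.1 |
| red | 3.00 | 8.6 |
| red | 4.00 | 8.8 |
| grey | 0.417 | 6.7 |
| grey | 1.33 | 14.1 |
| grey | 2.00 | 18.5 |
| grey | 3.00 | 22.2 |
| grey | 5.00 | 24.8 |
| grey | 6.00 | 25.3 |
| grey | 8.00 | 25.2 |

(scatter of a reading: 0.5 percentage points)

- west: at 4.0 h raise the temperature by 15 K, then wait 80 min
- north-west: at 4.0 h take out 90 % of the target then present, then wait 80 min
- south-east: at 4.0 h add free enzyme, 100 % of the amount charged, then wait 80 min
- south-west: change nothing and wait 80 min more

- in percentages every species weighs as the substrate in it: one side product counts as two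
- target taken out counts as made
- what may be going on: free enzyme -> unfolded enzyme; substrate + free enzyme -> target + free enzyme; substrate + target -> side product; 2 free enzyme -> spent catalyst
- additions bring no volume worth counting

- target, in percent of the substrate first charged, at 4.0 h
- which option adds most target ("none" when 2 percentage points or less is all one gets) (west / north-west / south-east / south-west / none)
- target present, with what was taken out counted in, in percent of the substrate first charged, after west
- target present, with what was taken out counted in, in percent of the substrate first charged, after south-west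

The step that joins two free enzyme runs with [free enzyme] squared (second-order deactivation). With no other loss of free enzyme, it leaves the fraction f = 1/(1 + t/τ), where τ is the time by which half the free enzyme is gone. If making follows f, target climbs as g·ln(1 + t/τ).

I try τ = 0.500 h. The red readings at 1.50 h and 0.667 h stand in the ratio 1.64, and the curve gives 1.64. The reading at 1.50 h then gives g = 6.64 %. The first reading stands 1.4 percentage points above this curve, more than the scatter of 0.5 points.

So the curve starts at 13.3 % of the charge per hour and has its knee at τ, at 4.60 %. At 4.0 h it would reach 14.6 %, but the readings level at 8.83 %. I read that level as a balance (a quasi-steady state) between making and the step from substrate + target, not as an end, and I commit to it for 4.0 h, when f = 11.1 %. The balance gives a loss constant of 0.167 h⁻¹.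

Over the 80 min of waiting, I reckon that the flask makes 1.7 points and loses 2 points, so it sags by 0.30 points. With 90 % of the target taken out, I reckon the loss shrinks to 0.2 points, so this option adds about 1.5 points to the target at 4.0 h, less than the margin of 2 points. Fresh enzyme lifts the free enzyme to 111 % of the amount charged, and I reckon that it makes 9.1 points; after a loss of 3 points it gains 6.1 points, so of the options I reckon I choose south-east. For west I reckon no number.

The forecast gives 8.9 %, south-east, 8.6 % and 8.8 %, and states: “By 4 h, red has about 0.1% of its enzyme active”, where my fraction left is 11.1 %.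

The flask gives 8.93 %, and south-east is best with 6.7 points. West ends at 4.49 % and waiting at 8.14 %.

    free enzyme → unfolded enzyme (k = 8.10 × 10⁻⁶ s⁻¹, Ea = 256 kJ mol⁻¹)
    substrate + free enzyme → target + free enzyme, rate k2*[substrate]^3*[free enzyme]/(1 + ([substrate]/Kh2)^3) (13.0 mM, k = 2.10 × 10⁵ L³ mol⁻³ s⁻¹, Ea = 10.0 kJ mol⁻¹)
    substrate + target → side product (k = 0.00220 L mol⁻¹ s⁻¹, Ea = 49.0 kJ mol⁻¹)
    2 free enzyme → spent catalyst (k = 58.0 L mol⁻¹ s⁻¹, Ea = 48.0 kJ mol⁻¹)
    (constants at 37 °C)

In the red flask, spent catalyst stood at 42.0 % of the catalyst charged after 0.400 h and at 85.5 % after 4.00 h, when free enzyme stood at 11.2 % and unfolded enzyme at 3.29 %. Each step taken net, target was made 2.39 times faster than it was used up at 0.990 h, but that ratio was 0.770 at 4.00 h, with side product at 18.2 %. Read at 15 h, the same flask has f = 3.23 % by my reckoning, free enzyme at 2.77 % and target at 3.75 %.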